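If you set partner below substrate on a plate, the bench rule for the limiting reagent says what stays behind: each partner turns one open intermediate into product, so open intermediate ends at the excess.

all flasks: free catalyst 0.49 mM
- north-east: substrate 0.049 M; partner 0.0343 M; a single well-mixed tank run continuously and read at steady state, 50 min in it on average
- west: substrate 0.049 M (fed, over 40.0 min); partner 0.0343 M; all but substrate at the start; substrate goes in evenly over 40.0 min, the run ends at 50 min; time 50 min
- south-east: substrate 0.049 M; partner 0.0343 M; everything together in a closed stirred flask, run for 50 min; time 50 min
- east: substrate 0.049 M; partner 0.0343 M (fed, over 40.0 min); all but partner at the start; partner goes in evenly over 40.0 min, the run ends at 50 min; time 50 min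

- the set-up with the highest amount of open intermediate at the outlet or at the end, in percent of the substrate put in ("none" if the first two lie within 2 percentage points) (north-east / west / south-east / east / none)
- amount of open intermediate at the outlet or at the end, in percent of the substrate put in, north-east
- amount of open intermediate at the outlet or at the end, in percent of the substrate put in, west
- amount of open intermediate at the outlet or at the end, in percent of the substrate put in, south-east
- amount of open intermediate at the outlet or at the end, in percent of the substrate put in, east

    free catalyst + open intermediate ⇌ catalyst intermediate (K1 = 29.0 L mol⁻¹, k1 = 921 L mol⁻¹ min⁻¹)
    partner + catalyst intermediate → free catalyst + product (k2 = 348 L mol⁻¹ min⁻¹)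
    substrate + free catalyst → free catalyst + open intermediate (k3 = 6560 L mol⁻¹ min⁻¹)
    substrate + free catalyst → spent catalyst (k4 = 2.59 L mol⁻¹ min⁻¹)

In south-east substrate opens by its catalysed step with a half-life of 0.22 min at the charged catalyst, much shorter than the run, so the question is how far partner gets. For south-east the rule gives 30.0% of the substrate, but it carries no clock.

Partner is used by catalyst intermediate, so its tail is pseudo-first-order. The back step runs at 31.8 min⁻¹, faster than partner's step even at the full charge, 11.9 min⁻¹, so I treat the binding as balanced. With c(open intermediate) at that excess and the binding constant 29.0 L mol⁻¹, I reckon a share 29.9% of the catalyst bound, the spent form set aside.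

Now work in powers of ten. The decade time, the minutes in which c(partner) falls tenfold at that bound share, is 45.1 min. It is shorter than the run of 50 min, but only just: the ratio is 1.11 decades, which by this reckoning leaves 7.80% of the partner in south-east. That puts my estimate 5.5 percentage points above the rule's figure, against a margin of 2 points, so here the rule has crossed its border. I commit to 35.5% for south-east and stop there, leaving the fed flasks and the tank unreckoned.

The forecast, holding that “the partner-consuming step controls the outcome”, gives 45.8% for north-east, 39.2% for west, 33% for south-east and 41.7% for east, with north-east best.

The simulation puts north-east first: north-east 45.8%, east 41.7%, west 39.2%, south-east 32.9%.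

North-east leads south-east by 13 points; with the way back from catalyst intermediate to free catalyst + open intermediate taken away, the lead is 1.9 points and north-east no longer counts as best, so that way back is at most the largest single effect on the lead. South-east kept 4.66% of its partner, which is 1.33 decades against the 1.11 from the decade time of 45.1 min. The south-east flask with 0.021 M of partner has a decade time of 30.1 min, which reckons 2.18% of its partner left, and it kept 2.1%.

The numbers come from no measurement.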